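## Retrosynthetic overview
1. The C-4' carbinol and the free phenol come last, by 1,2-reduction of an enedione followed by desilylation.
2. Key disconnection: the bicyclo[3.2.1]octane core arises by ring expansion of a cyclobutane-fused enedione (bicyclo[4.2.0] to bicyclo[3.2.1]). C-6'–C-7 breaks, C-3'–C-7 forms, and one O-methyl is relayed from O-4' to O-5'.
3. The cyclobutane comes from an enantioselective, stepwise titanium TADDOLate (2+2) annulation of 5-allyl-2,3-dimethoxy-1,4-benzoquinone with O-silyl (E)-isoeugenol (C-8–C-1' first, then C-7–C-6').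
4. The quinone comes from squaric acid plus a C5 dienyl unit (2,3-dibromopropene + vinyl Grignard). The alkene comes from catechol plus (E)-propenylboronic acid.
5. Ring order: arene (bought), then the quinone six-membered ring, then the four-membered ring. Expanding the four-membered ring gives the five-membered ketone ring and closes the seven-membered ring at the same time.

Locants C-7 to C-9 and C-1' to C-6' follow neolignan numbering: C-1' carries allyl, C-2' is the bridging C=O, C-3' carries OMe, C-4' carries OH, C-5' carries OMe.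

Assumption: the (R,R)-TADDOLate shields the quinone face that leads to the (1'R,8R) series drawn. If the sense of induction is opposite, the (S,S)-ligand is used.

## Route

Step 1
Reactants: 1 catechol (benzene-1,2-diol)
Product: 2 guaiacol (2-methoxyphenol)
Conditions: MeI (1.0 equiv), K2CO3, acetone, reflux
Reagents that add atoms: iodomethane CI
Why: Williamson mono-O-methylation with limiting MeI gives the mono-ether, which separates easily from catechol and veratrole.

Step 2
Reactants: 2 guaiacol
Product: 3 4-bromo-2-methoxyphenol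
Conditions: NBS, MeCN, 0 °C
Reagents that add atoms: N-bromosuccinimide O=C1CCC(=O)N1Br
Why: Electrophilic aromatic bromination goes para to the free OH, the strongest director.

Step 3
Reactants: 3 4-bromo-2-methoxyphenol
Product: 4 (4-bromo-2-methoxyphenoxy)tri(propan-2-yl)silane
Conditions: TIPSCl, imidazole, DMF, rt
Reagents that add atoms: chlorotri(propan-2-yl)silane CC(C)[Si](Cl)(C(C)C)C(C)C
Why: Silylation masks the phenol with a group that survives aqueous base, titanium Lewis acids and MeOTf.

Step 4
Reactants: 4 (4-bromo-2-methoxyphenoxy)tri(propan-2-yl)silane; 5 (E)-prop-1-en-1-ylboronic acid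
Product: 6 {2-methoxy-4-[(E)-prop-1-en-1-yl]phenoxy}tri(propan-2-yl)silane
Conditions: Pd(dppf)Cl2 (3 mol %), K2CO3, 1,4-dioxane/H2O, 80 °C
Reagents that add atoms: none
Why: Suzuki–Miyaura coupling transfers the propenyl group with retention of the E geometry.

Step 5
Reactants: 7 squaric acid
Product: 8 dimethyl squarate
Conditions: HC(OMe)3, MeOH, reflux
Reagents that add atoms: trimethyl orthoformate COC(OC)OC
Why: Orthoformate-driven esterification of the vinylogous diacid is a standard preparation and needs no added acid or base.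

Step 6
Reactants: 9 2,3-dibromoprop-1-ene; 10 vinylmagnesium bromide
Product: 11 2-bromopenta-1,4-diene
Conditions: CuI (5 mol %), THF, −10 °C to rt
Reagents that add atoms: none
Why: Copper-catalysed allylic substitution by the Grignard reagent replaces only the allylic bromide, and direct and allyl-shifted attack give the same product.

Step 7
Reactants: 11 2-bromopenta-1,4-diene; 8 dimethyl squarate
Product: 13 (±)-4-hydroxy-2,3-dimethoxy-4-(penta-1,4-dien-2-yl)cyclobut-2-en-1-one, via penta-1,4-dien-2-yllithium 12 (not isolated)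
Conditions: t-BuLi (2 equiv), Et2O, −78 °C; then 8, THF, −78 °C; aq NH4Cl
Reagents that add atoms: none
Why: Lithium–bromine exchange and 1,2-addition to one squarate carbonyl stop cleanly at mono-addition at −78 °C, and the racemic carbinol centre is erased in step 8.

Step 8
Reactants: 13 (±)-4-hydroxy-2,3-dimethoxy-4-(penta-1,4-dien-2-yl)cyclobut-2-en-1-one
Product: 16 5-allyl-2,3-dimethoxy-1,4-benzoquinone, via dienylketene 14 (not isolated), via allyldimethoxyhydroquinone 15 (not isolated)
Conditions: p-xylene, 138 °C; then Ag2O, rt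
Reagents that add atoms: none
Why: The Moore rearrangement (thermal opening to ketene 14, six-electron closure, tautomerisation) builds the tetraoxygenated ring with allyl next to a carbonyl, and Ag2O oxidises hydroquinone 15.

Step 9
Reactants: 16 5-allyl-2,3-dimethoxy-1,4-benzoquinone; 6 {2-methoxy-4-[(E)-prop-1-en-1-yl]phenoxy}tri(propan-2-yl)silane
Product: 17 (1S,6R,7R,8R)-6-allyl-3,4-dimethoxy-7-methyl-8-[3-methoxy-4-(triisopropylsilyloxy)phenyl]bicyclo[4.2.0]oct-3-ene-2,5-dione (cis-fused; methyl syn to the six-membered ring; aryl anti to it and trans to methyl)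
Conditions: TiCl2(OiPr)2 (1.2 equiv), (R,R)-TADDOL, 4 Å MS, toluene/CH2Cl2, −78 °C; then H2O
Reagents that add atoms: none
Why: In this titanium-promoted stepwise (2+2) quinone–styrene annulation the TADDOLate chelates the less hindered carbonyl/methoxy pair and activates the allyl-bearing carbon, the alkene β-carbon adds on the open face (setting C-1' and C-8), and the titanium enolate carbon traps the benzylic cation at −78 °C before bond rotation, which gives the cis-fused ring with methyl and aryl trans.

Step 10
Reactants: 17 the cyclobutane-fused enedione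
Product: 20 (1S,5R,6R,7S)-5-allyl-1,3-dimethoxy-6-methyl-7-[3-methoxy-4-(triisopropylsilyloxy)phenyl]bicyclo[3.2.1]oct-3-ene-2,8-dione, via benzylic cation triflate 18 (not isolated), via bicyclic methyloxocarbenium triflate 19 (not isolated)
Conditions: MeOTf (10 mol %), 2,6-di-tert-butyl-4-methylpyridine (15 mol %), CH2Cl2, −20 °C to rt
Reagents that add atoms: none
Why: Proposed new method: in this methyl-cation-relay ring expansion MeOTf O-methylates the less hindered vinylogous-ester carbonyl (C-5'), the strained C-6'–C-7 bond heterolyses to methyl enol ether/benzylic cation 18 (driven by strain release and p-silyloxyaryl stabilisation), C-7 recloses on the methoxy enol ether carbon C-3' on the only face the C-8 tether allows with aryl endo and trans to the exo methyl (setting C-3' and C-7 while C-1' and C-8 stay untouched), and triflate demethylates oxocarbenium 19 to regenerate MeOTf, so the four-membered ring becomes the five-membered ketone ring in a net isomerisation, the closest known reaction types being the Lewis-acid rearrangement of quinone–styrene cyclobutanes and the cationic (5+2) annulation of quinone monoketals, neither shown as a methyl-transfer-catalysed isomerisation nor onto a methoxy-bearing terminus.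

Step 11
Reactants: 20 the bicyclo[3.2.1]octenedione
Product: 21 (1R,4S,5R,6S,7R)-1-allyl-4-hydroxy-3,5-dimethoxy-7-methyl-6-[3-methoxy-4-(triisopropylsilyloxy)phenyl]bicyclo[3.2.1]oct-2-en-8-one
Conditions: NaBH4, CeCl3·7H2O, MeOH, −78 °C
Reagents that add atoms: none
Why: Luche 1,2-reduction takes the enone carbonyl C-4' rather than the bridging ketone C-2' (flanked by two quaternary carbons), and hydride arrives syn to the one-carbon bridge because the endo aryl covers the other face, which sets (4'S).

Step 12
Reactants: 21 the silyl-protected alcohol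
Product: 22 target, (1R,4S,5R,6S,7R)-1-allyl-4-hydroxy-6-(4-hydroxy-3-methoxyphenyl)-3,5-dimethoxy-7-methylbicyclo[3.2.1]oct-2-en-8-one = (7S,8R,1'R,3'R,4'S)
Conditions: TBAF, AcOH, THF, 0 °C
Reagents that add atoms: none
Why: Acetic-acid-buffered fluoride desilylation frees the phenol without retro-aldol cleavage of the β-hydroxy ketone or loss of the enol ether.

## Compound list
1 | catechol | Oc1ccccc1O | starting material
2 | guaiacol | COc1ccccc1O | intermediate
3 | 4-bromo-2-methoxyphenol | COc1cc(Br)ccc1O | intermediate
4 | (4-bromo-2-methoxyphenoxy)tri(propan-2-yl)silane | COc1cc(Br)ccc1O[Si](C(C)C)(C(C)C)C(C)C | intermediate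
5 | (E)-prop-1-en-1-ylboronic acid | C/C=C/B(O)O | starting material
6 | {2-methoxy-4-[(E)-prop-1-en-1-yl]phenoxy}tri(propan-2-yl)silane | C/C=C/c1ccc(O[Si](C(C)C)(C(C)C)C(C)C)c(OC)c1 | intermediate
7 | squaric acid | OC1=C(O)C(=O)C1=O | starting material
8 | dimethyl squarate | COC1=C(OC)C(=O)C1=O | intermediate
9 | 2,3-dibromoprop-1-ene | C=C(Br)CBr | starting material
10 | vinylmagnesium bromide | C=C[Mg]Br | starting material
11 | 2-bromopenta-1,4-diene | C=CCC(Br)=C | intermediate
12 | penta-1,4-dien-2-yllithium (not isolated) | [Li]C(=C)CC=C | intermediate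
13 | (±)-4-hydroxy-2,3-dimethoxy-4-(penta-1,4-dien-2-yl)cyclobut-2-en-1-one (racemic, centre erased in step 8) | COC1=C(OC)C(O)(C(=C)CC=C)C1=O | intermediate
14 | (3Z)-4-hydroxy-2,3-dimethoxy-5-methylideneocta-1,3,7-trien-1-one, dienylketene (not isolated) | O=C=C(OC)/C(OC)=C(/O)C(=C)CC=C | intermediate
15 | 5-allyl-2,3-dimethoxybenzene-1,4-diol (not isolated) | C=CCc1cc(O)c(OC)c(OC)c1O | intermediate
16 | 5-allyl-2,3-dimethoxy-1,4-benzoquinone | C=CCC1=CC(=O)C(OC)=C(OC)C1=O | intermediate
17 | (1S,6R,7R,8R)-cyclobutane-fused enedione (see step 9) | C=CC[C@@]12[C@@H](C(=O)C(OC)=C(OC)C1=O)[C@H](c1ccc(O[Si](C(C)C)(C(C)C)C(C)C)c(OC)c1)[C@H]2C | intermediate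
18 | ring-opened benzylic cation triflate: 6-allyl-2,3,4-trimethoxycyclohexa-2,4-dienone carrying the 1-arylpropan-1-ylium-2-yl group at C-6, C-1' and C-8 as in 17 (not isolated) | C=CC[C@]1(C=C(OC)C(OC)=C(OC)C1=O)[C@H](C)[CH+]c1ccc(O[Si](C(C)C)(C(C)C)C(C)C)c(OC)c1.[O-]S(=O)(=O)C(F)(F)F | intermediate
19 | bicyclo[3.2.1] O-4'-methyloxocarbenium triflate (not isolated) | C=CC[C@@]12C=C(OC)C(=[O+]C)[C@@](OC)(C1=O)[C@H](c1ccc(O[Si](C(C)C)(C(C)C)C(C)C)c(OC)c1)[C@H]2C.[O-]S(=O)(=O)C(F)(F)F | intermediate
20 | (1S,5R,6R,7S)-bicyclo[3.2.1]oct-3-ene-2,8-dione (see step 10) | C=CC[C@@]12C=C(OC)C(=O)[C@@](OC)(C1=O)[C@H](c1ccc(O[Si](C(C)C)(C(C)C)C(C)C)c(OC)c1)[C@H]2C | intermediate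
21 | (1R,4S,5R,6S,7R)-silyl-protected alcohol (see step 11) | C=CC[C@@]12C=C(OC)[C@H](O)[C@@](OC)(C1=O)[C@H](c1ccc(O[Si](C(C)C)(C(C)C)C(C)C)c(OC)c1)[C@H]2C | intermediate
22 | CNP0330966.1 | C=CC[C@@]12C=C(OC)[C@H](O)[C@@](OC)(C1=O)[C@H](c1ccc(O)c(OC)c1)[C@H]2C | target

## Step count and risks
Total steps: 12. Longest linear sequence: 8 (steps 1, 2, 3, 4, 9, 10, 11, 12).

**Step 10 (the proposed new ring expansion).** The methyl relay may stall, or cation 18 may drain through carbonyl-oxygen capture to a hydrobenzofuran isomer. The fallback uses known chemistry, sets out from 6 and 16, and comes back at 20. The cyclobutane is bypassed. Quinone 16 and alkene 6 are combined with the same titanium TADDOLate enriched in TiCl4 at −78 to −20 °C, which are the conditions of the known direct formal (5+2) quinone–propenylarene annulation. This gives the 5'-O-desmethyl diosphenol of 20 F1, with the O-4' methyl lost to chloride. F1 is then O-methylated with MeI/K2CO3 in acetone to give 20.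

**Step 9 (regiochemistry at the allyl-bearing carbon and level of induction with a second methoxy group on the quinone).** The fallback sets out from 6 and 16 and comes back at 17. The annulation is run with the achiral promoter TiCl4/Ti(OiPr)4 (1:1, CH2Cl2, −78 °C), the mixture under which such cyclobutanes form most reliably. The racemate is separated by preparative HPLC on an amylose tris(3,5-dimethylphenylcarbamate) phase into 17 and the enantiomeric cyclobutane F2. This replaces asymmetric induction with resolution.

**Step 7 (the skipped dienyllithium 12 can isomerise by bis-allylic proton transfer).** The fallback sets out from 8 and 10 and comes back at 15, which the Ag2O of step 8 turns into 16. It runs as follows: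
- Vinylmagnesium bromide 10 is added to 8 (THF, −78 °C) to give 4-hydroxy-2,3-dimethoxy-4-vinylcyclobut-2-en-1-one F3.
- Thermolysis in p-xylene gives 2,3-dimethoxybenzene-1,4-diol F4.
- Ag2O gives 2,3-dimethoxy-1,4-benzoquinone F5.
- Hosomi–Sakurai allylation with allyltrimethylsilane/TiCl4 (CH2Cl2, −78 °C) puts the allyl group on the symmetric quinone and delivers 15.

## Further compounds
F1 | step 10 | 5'-O-desmethyl diosphenol of 20: 5-allyl-3-hydroxy-1-methoxy-6-methyl-7-[3-methoxy-4-(triisopropylsilyloxy)phenyl]bicyclo[3.2.1]oct-3-ene-2,8-dione, stereocentres as in 20 | C=CC[C@@]12C=C(O)C(=O)[C@@](OC)(C1=O)[C@H](c1ccc(O[Si](C(C)C)(C(C)C)C(C)C)c(OC)c1)[C@H]2C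
F2 | step 9 | enantiomer of 17, (1R,6S,7S,8S) | C=CC[C@]12[C@H](C(=O)C(OC)=C(OC)C1=O)[C@@H](c1ccc(O[Si](C(C)C)(C(C)C)C(C)C)c(OC)c1)[C@@H]2C
F3 | step 7 | (±)-4-hydroxy-2,3-dimethoxy-4-vinylcyclobut-2-en-1-one | C=CC1(O)C(OC)=C(OC)C1=O
F4 | step 7 | 2,3-dimethoxybenzene-1,4-diol | COc1c(O)ccc(O)c1OC
F5 | step 7 | 2,3-dimethoxy-1,4-benzoquinone | COC1=C(OC)C(=O)C=CC1=O
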